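The data stem from a simulated flask with made-up constants; noise was put on by code.

If one catalyst takes both mirror-image substrates by steps first order in each, they see the same catalyst and reagent at every moment. Each then loses a fixed multiple of the other's half-lives, and this is a kinetic resolution. We count the half-lives by which the left-handed substrate has got ahead:

gap = ln([right-handed substrate]/[left-handed substrate]) / ln(2)

excess = (2^gap − 1) / (2^gap + 1)

in all of them: left-handed substrate 13 mM; right-handed substrate 13 mM; added ligand 69 µM

| flask | reagent | free catalyst | remark | time |
|---|---|---|---|---|
| cedar | 1.5 equiv | 1.2 mol% | run made earlier |  |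
| oak | 1.5 equiv | 6.1 mol% | run made earlier |  |
| Monday's | 1.50 equiv | 1 mol% |  | 10 d |
| Tuesday's | 1.50 equiv | 4 mol% |  | 10 d |

| run | time / d | right-handed substrate / % | left-handed substrate / % |
|---|---|---|---|
| cedar | 0.417 | 47 | 47 |
| cedar | 1.25 | 50 | 45 |
| cedar | 2.50 | 43 | 41 |
| cedar | 4.00 | 45 | 38 |
| cedar | 5.00 | 45 | 37 |
| oak | 0.417 | 43 | 39 |
| oak | 1.25 | 42 | 27 |
| oak | 2.50 | 35 | 22 |
| oak | 4.00 | 30 | 15 |
| oak | 5.00 | 27 | 13 |

(readings scatter by 1.5 percentage points)

- free catalyst is single-handed; left-handed substrate and right-handed substrate are mirror images of each other, charged as a racemate, each of them at the stated concentration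
- the analysis behind the earlier runs scatters by 1.5 percentage points, standard deviation
- an excess is below zero if the other one leads

1. the winner by excess of right-handed substrate over left-handed substrate among what is left of the two; "neither" if no more than 2 percentage points parts them (Monday's / Tuesday's / neither)
2. excess of right-handed substrate over left-handed substrate among what is left of the two at the end, Monday's
3. excess of right-handed substrate over left-handed substrate among what is left of the two at the end, Tuesday's

We build the reckoning from oak, whose gap at its last reading is larger than cedar's, and we take the gap to scale with loading.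

First, the main step by itself, running steadily. Oak's gap at 2.50 d is 0.670. Growing in proportion to time and loading, it gives Tuesday's:

gap = 1.76, excess 54.4%

Second, the slowing. By 5.00 d oak's gap is 1.05, so the second stretch added a fraction 0.574 of the first. If each later stretch adds that same fraction of the one before, two more stretches give oak's gap at 10 d, the quantity we carry, 1.40. Scaled by loading:

Monday's: gap 0.230, excess 7.95%

Tuesday's: gap 0.919, excess 30.8%

Last, the added ligand. A ligand holding a fixed amount of catalyst costs a small loading most, yet cedar's gap at 5.00 d, 0.282, is larger than the 0.207 scaled from oak. Those two cedar readings stand 8 percentage points apart, each scattering by 1.5 points, so we correct nothing.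

The forecast names Tuesday's, with 8% for Monday's and 33% for Tuesday's, a little above ours for Tuesday's, and holds that “Both runs slow down with time in the same way regardless of loading”.

The flask gives Tuesday's, with 10.4% for Monday's and 30.3% for Tuesday's.

    reagent + free catalyst → spent catalyst (k = 2.30 × 10⁻⁴ M⁻¹ s⁻¹)
    reagent + free catalyst + left-handed substrate → free catalyst + left-handed product (k = 0.910 M⁻² s⁻¹)
    reagent ⇌ dormant form (K = 0.730, k = 5.60 × 10⁻⁵ s⁻¹)
    free catalyst + added ligand ⇌ idle complex, settled at all times (K = 3100 M⁻¹)
    reagent + free catalyst + right-handed substrate → free catalyst + right-handed product (k = 0.430 M⁻² s⁻¹)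

Tuesday's ends with 15.3% left-handed and 28.5% right-handed substrate, and 14% of its reagent remains. Its excess corresponds to a gap of 0.903, against our 0.919. Put to a flask like Monday's but with 0.4 mol% of free catalyst, 1.40 scales to a gap of 0.0919, an excess of 3.18%, and that flask stands at 4.41%.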